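**Retrosynthetic overview**
1. Target 31 ← hydroxyl-directed epoxidation of the C8=C9 (Z) alkene of triacetate 30; the three acetates come from one global acetylation, C12-OH from a chelation-controlled ketone reduction.
2. Dihydropyran and nine-membered carbocycle are formed together (C4=C4a, then C4a–C11a and O2–C1) by a domino Knoevenagel / intramolecular inverse-demand hetero-Diels–Alder reaction of aldehyde 16 with β-keto aldehyde 23; the exocyclic methylene is masked as CH2SePh.
3. 16 ← B-alkyl Suzuki coupling of (Z)-vinyl iodide 8 (from geraniol; Sharpless epoxidation sets C7) with allyl selenide 11 (from isoprenol).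
4. 23 ← L-proline aldol of hydroxyacetone with 2-chloro-2-methylpropanal (sets C13 and C14), chlorohydrin-to-epoxide closure, formylation.
5. Ring order: side-chain epoxide (step 13) → pyran + cyclononene together (step 15) → ring epoxide last (step 19).

Assumption: xenicane numbering is used (O2, C1 acetal, C3=C4, C4a/C11a fusion, C5–C11 carbocycle, C12–C15 side chain, C19 exocyclic CH2); C11 in 12–16 and 24–26, the enol ether geometry in 15, 16 and 24, and the anomeric centre in 25–29 are carried as mixtures because each is erased or reset later; 2-chloro-2-methylpropanal is taken as a catalogue chemical.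

**Step 1**
Reactants: 1 geraniol
Product: 2 (2S,3S)-2,3-epoxygeraniol
Conditions: Ti(OiPr)4 (5 mol%), L-(+)-DET (7.5 mol%), t-BuOOH, 4 Å MS, CH2Cl2, −20 °C
Reagents that add atoms: tert-butyl hydroperoxide CC(C)(C)OO
Why: Sharpless asymmetric epoxidation of the allylic alcohol; the L-(+)-tartrate catalyst gives the (2S,3S)-epoxide, whose C3 becomes the C7 carbinol, and the remote alkene is untouched.

**Step 2**
Reactants: 2 (2S,3S)-2,3-epoxygeraniol
Product: 3 (2R,3S)-2-(chloromethyl)-3-methyl-3-(4-methylpent-3-en-1-yl)oxirane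
Conditions: PPh3, CCl4, NaHCO3, reflux
Reagents that add atoms: carbon tetrachloride ClC(Cl)(Cl)Cl
Why: Appel chlorination of the primary alcohol under neutral conditions leaves the epoxide and both stereocentres intact.

**Step 3**
Reactants: 3 (2R,3S)-2-(chloromethyl)-3-methyl-3-(4-methylpent-3-en-1-yl)oxirane
Product: 5 (S)-1-iodo-3,7-dimethyloct-6-en-1-yn-3-ol, via dilithium alkoxide acetylide 4 (not isolated)
Conditions: n-BuLi (3.2 equiv), THF, −78 → −20 °C; then I2 (1.05 equiv), −78 °C; aq. NH4Cl/Na2S2O3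
Reagents that add atoms: iodine II
Why: Base-induced double elimination of the 2,3-epoxy chloride (Yadav-type alkyne synthesis) gives the tertiary propargylic alkoxide with retention, since its C–O bond is never broken, and the lithium acetylide is iodinated in the same flask.

**Step 4**
Reactants: 5 (S)-1-iodo-3,7-dimethyloct-6-en-1-yn-3-ol
Product: 6 (3S,1Z)-1-iodo-3,7-dimethylocta-1,6-dien-3-ol
Conditions: 2-nitrobenzenesulfonyl hydrazide (NBSH), Et3N, THF/i-PrOH, 23 °C
Reagents that add atoms: none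
Why: Diimide reduction adds H2 syn to the iodoalkyne to give the (Z)-vinyl iodide, while the trisubstituted alkene is not reduced.

**Step 5**
Reactants: 6 (3S,1Z)-1-iodo-3,7-dimethylocta-1,6-dien-3-ol
Product: 7 (3S,1Z)-1-iodo-3,7-dimethyl-3-[(triethylsilyl)oxy]octa-1,6-diene
Conditions: TESOTf, 2,6-lutidine, CH2Cl2, −78 → 0 °C
Reagents that add atoms: triethylsilyl triflate CC[Si](CC)(CC)OS(=O)(=O)C(F)(F)F
Why: Silylation of the tertiary alcohol with a silyl triflate protects C7-OH so that it cannot add (oxa-Michael) to the heterodiene in step 15.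

**Step 6**
Reactants: 7 (3S,1Z)-1-iodo-3,7-dimethyl-3-[(triethylsilyl)oxy]octa-1,6-diene
Product: 8 methyl (4S,5Z)-6-iodo-4-methyl-4-[(triethylsilyl)oxy]hex-5-enoate
Conditions: O3, NaOH (2.5 M in MeOH), CH2Cl2, −78 °C
Reagents that add atoms: ozone [O-][O+]=O; methanol CO
Why: Marshall ozonolysis in methanolic base converts the electron-rich trisubstituted alkene directly into the methyl ester, while the electron-poor vinyl iodide reacts far more slowly.

**Step 7**
Reactants: 9 3-methylbut-3-en-1-ol (isoprenol)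
Product: 11 3-[(phenylselanyl)methyl]but-3-en-1-ol, via isoprenol dianion 10 (not isolated)
Conditions: n-BuLi (2.2 equiv), TMEDA, Et2O, 0 → 23 °C; then (PhSe)2, THF, −78 → 0 °C; aq. NH4Cl
Reagents that add atoms: diphenyl diselenide c1ccc(cc1)[Se][Se]c1ccccc1
Why: Allylic metalation of isoprenol to its O,C-dianion and selenenylation of the allyl anion; the 2-substituted allyl selenide is degenerate toward 1,3-selenium shift.

**Step 8**
Reactants: 11 3-[(phenylselanyl)methyl]but-3-en-1-ol; 8 methyl (4S,5Z)-6-iodo-4-methyl-4-[(triethylsilyl)oxy]hex-5-enoate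
Product: 13 methyl (4S,5Z)-10-hydroxy-4-methyl-8-[(phenylselanyl)methyl]-4-[(triethylsilyl)oxy]dec-5-enoate, via B-alkyl-9-BBN borane 12 (not isolated)
Conditions: 9-BBN-H (2.2 equiv), THF, 0 → 23 °C; then 8, Pd(dppf)Cl2 (5 mol%), AsPh3, Cs2CO3, DMF/H2O, 23 °C
Reagents that add atoms: none
Why: 9-BBN hydroborates the 1,1-disubstituted alkene at its terminal carbon and B-alkyl Suzuki–Miyaura coupling joins C10 to C9 with retention of the Z geometry; the new C11 centre is unselective and is erased in step 16.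

**Step 9**
Reactants: 13 methyl (4S,5Z)-10-hydroxy-4-methyl-8-[(phenylselanyl)methyl]-4-[(triethylsilyl)oxy]dec-5-enoate
Product: 14 methyl (4S,5Z)-4-methyl-10-oxo-8-[(phenylselanyl)methyl]-4-[(triethylsilyl)oxy]dec-5-enoate
Conditions: SO3·pyridine, DMSO, i-Pr2NEt, CH2Cl2, 0 °C
Reagents that add atoms: none
Why: Parikh–Doering oxidation of the primary alcohol; activated DMSO does not oxidise the selenide and leaves silyl ether and ester alone.

**Step 10**
Reactants: 14 methyl (4S,5Z)-4-methyl-10-oxo-8-[(phenylselanyl)methyl]-4-[(triethylsilyl)oxy]dec-5-enoate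
Product: 15 methyl (4S,5Z)-10-[(tert-butyldimethylsilyl)oxy]-4-methyl-8-[(phenylselanyl)methyl]-4-[(triethylsilyl)oxy]deca-5,9-dienoate
Conditions: TBSOTf, Et3N, CH2Cl2, −78 → 0 °C
Reagents that add atoms: tert-butyldimethylsilyl triflate CC(C)(C)[Si](C)(C)OS(=O)(=O)C(F)(F)F
Why: Soft enolisation and O-silylation of the aldehyde gives the silyl enol ether dienophile; its geometry does not matter because C1 is reset in step 18, and the ester is not enolised under these conditions.

**Step 11**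
Reactants: 15 methyl (4S,5Z)-10-[(tert-butyldimethylsilyl)oxy]-4-methyl-8-[(phenylselanyl)methyl]-4-[(triethylsilyl)oxy]deca-5,9-dienoate
Product: 16 (4S,5Z)-10-[(tert-butyldimethylsilyl)oxy]-4-methyl-8-[(phenylselanyl)methyl]-4-[(triethylsilyl)oxy]deca-5,9-dienal
Conditions: DIBAL-H (1.1 equiv), toluene, −78 °C; Rochelle salt
Reagents that add atoms: none
Why: Partial DIBAL-H reduction of the methyl ester at −78 °C (stable tetrahedral aluminate) frees the C4a aldehyde without touching the silyl enol ether.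

**Step 12**
Reactants: 17 hydroxyacetone; 18 2-chloro-2-methylpropanal
Product: 19 (3S,4R)-5-chloro-3,4-dihydroxy-5-methylhexan-2-one
Conditions: L-proline (30 mol%), DMSO, 23 °C
Reagents that add atoms: none
Why: List-type L-proline-catalysed direct aldol (enamine, Houk–List transition state) of hydroxyacetone with a non-enolisable α-chloro aldehyde gives the anti-diol and sets C13 and C14.

**Step 13**
Reactants: 19 (3S,4R)-5-chloro-3,4-dihydroxy-5-methylhexan-2-one
Product: 21 (1S)-1-[(2R)-3,3-dimethyloxiran-2-yl]-1-{[(triisopropylsilyl)oxy]methoxy}propan-2-one, via epoxy ketol 20 (not isolated)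
Conditions: K2CO3, MeOH, 0 °C; then TOMCl, i-Pr2NEt, Bu4NI (cat.), CH2Cl2, 0 → 23 °C
Reagents that add atoms: (triisopropylsiloxy)methyl chloride CC(C)[Si](OCCl)(C(C)C)C(C)C
Why: The alkoxide next to the tertiary chloride closes the epoxide (3-exo-tet, C14–O bond kept, so C14 is retained), and the remaining ketol OH is alkylated as a TOM ether, which chelates zinc in step 17 and is cleaved by fluoride in step 18.

**Step 14**
Reactants: 21 (1S)-1-[(2R)-3,3-dimethyloxiran-2-yl]-1-{[(triisopropylsilyl)oxy]methoxy}propan-2-one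
Product: 23 (4S)-4-[(2R)-3,3-dimethyloxiran-2-yl]-3-oxo-4-{[(triisopropylsilyl)oxy]methoxy}butanal (enol form), via lithium enolate 22 (not isolated)
Conditions: LDA (1.1 equiv), THF, −78 °C; then HCO2CH2CF3, −78 °C; aq. NH4Cl; used crude
Reagents that add atoms: 2,2,2-trifluoroethyl formate O=COCC(F)(F)F
Why: Kinetic deprotonation at the methyl group and crossed-Claisen formylation give the β-keto aldehyde, which is held as its enolate/enol so C13 is not epimerised.

**Step 15**
Reactants: 16 (4S,5Z)-10-[(tert-butyldimethylsilyl)oxy]-4-methyl-8-[(phenylselanyl)methyl]-4-[(triethylsilyl)oxy]deca-5,9-dienal; 23 (4S)-4-[(2R)-3,3-dimethyloxiran-2-yl]-3-oxo-4-{[(triisopropylsilyl)oxy]methoxy}butanal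
Product: 25 (4aS,7S,11aR)-trans-fused 1-silyloxy-dihydropyran/(8Z)-cyclononene: 1-OTBS; 7-OTES; 11-CH2SePh; 12-oxo; 13-OTOM (13S); 14R,15-epoxide, via Knoevenagel 2-acyl enal 24 (not isolated)
Conditions: EDDA (20 mol%), Na2SO4, MeCN, 0 °C (0.1 M); then dilute to 2 mM, 50 °C
Reagents that add atoms: none
Why: Proposed new method: amine-salt-catalysed Knoevenagel condensation of 16 with the CH-acidic β-keto aldehyde 23 gives the 2-acyl enal 24, a very electron-poor 1-oxa-1,3-diene whose unhindered formyl C=O/C=C unit adds the tethered silyl enol ether in an intramolecular inverse-electron-demand hetero-Diels–Alder reaction that closes the dihydropyran and the nine-membered ring at once (the cis alkene and the quaternary C7 preorganise the seven-atom tether, an exo-tether transition state is expected to give the trans 4a,11a fusion, and C7 is expected to direct the face to 4aS,11aR); the closest known reaction type is Tietze's domino Knoevenagel/intramolecular hetero-Diels–Alder reaction, established for five- and six-membered tether rings.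

**Step 16**
Reactants: 25 the hetero-Diels–Alder adduct (11-CH2SePh)
Product: 27 (4aS,7S,11aR)-11-methylene analogue: 1-OTBS; 7-OTES; 8Z-ene; 12-oxo; 13-OTOM (13S); 14R,15-epoxide, via selenoxide 26 (not isolated)
Conditions: mCPBA (1.05 equiv), CH2Cl2, −78 °C; then i-Pr2NH, 23 °C
Reagents that add atoms: none
Why: Selenide oxidation and selenoxide syn-elimination; only C11–H is β to selenium, so the exocyclic methylene forms regiospecifically and the C11 epimers converge.

**Step 17**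
Reactants: 27 the 12-ketone with exocyclic methylene
Product: 28 (4aS,7S,11aR,12R,13R,14R)-12-alcohol: 1-OTBS; 7-OTES; 13-OTOM; 14,15-epoxide
Conditions: Zn(BH4)2, Et2O, −20 → 0 °C; aq. NaHCO3/Rochelle salt
Reagents that add atoms: none
Why: Chelation-controlled 1,2-reduction (Cram chelate, Zn bridging C12=O and the C13 alkoxymethyl oxygen) delivers hydride anti to C14 and gives the 12,13-anti (12R) alcohol.

**Step 18**
Reactants: 28 the (12R)-alcohol
Product: 30 (1R,4aS,7S,11aR,12R,13R,14R)-1,12,13-triacetate with free 7-OH and 8Z-ene (8,9-deoxy target), via lactol tetraol 29 (not isolated)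
Conditions: TBAF/AcOH (1:1), THF, 0 → 23 °C; then Ac2O, pyridine, DMAP (cat.), CH2Cl2, 0 °C
Reagents that add atoms: acetic anhydride CC(=O)OC(C)=O
Why: Fluoride removes the TES, anomeric TBS and TOM groups, and basic acetylation esterifies the lactol, C12-OH and C13-OH but not the tertiary C7-OH; the equatorial lactol anomer is expected to acylate faster, giving the 1,11a-trans (1R) acetate.

**Step 19**
Reactants: 30 the triacetate
Product: 31 target CNP0134792.1
Conditions: VO(acac)2 (5 mol%), t-BuOOH (decane), CH2Cl2, 0 °C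
Reagents that add atoms: tert-butyl hydroperoxide CC(C)(C)OO
Why: Hydroxyl-directed vanadium-catalysed epoxidation (Sharpless–Michaelson) of the (Z)-allylic tertiary alcohol delivers oxygen syn to the C7-OH and gives the cis-epoxy alcohol (8R,9R), while the undirected enol ether and exocyclic methylene stay intact.

**Compound list**
1 | geraniol | CC(C)=CCC/C(C)=C/CO | starting material
2 | (2S,3S)-2,3-epoxygeraniol | OC[C@@H]1O[C@@]1(C)CCC=C(C)C | intermediate
3 | (2R,3S)-2-(chloromethyl)-3-methyl-3-(4-methylpent-3-en-1-yl)oxirane | ClC[C@@H]1O[C@@]1(C)CCC=C(C)C | intermediate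
4 | dilithium alkoxide acetylide of (S)-3,7-dimethyloct-6-en-1-yn-3-ol | [Li+].[Li+].[C-]#C[C@@](C)([O-])CCC=C(C)C | intermediate
5 | (S)-1-iodo-3,7-dimethyloct-6-en-1-yn-3-ol | IC#C[C@@](C)(O)CCC=C(C)C | intermediate
6 | (3S,1Z)-1-iodo-3,7-dimethylocta-1,6-dien-3-ol | I/C=C\[C@@](C)(O)CCC=C(C)C | intermediate
7 | (3S,1Z)-1-iodo-3,7-dimethyl-3-[(triethylsilyl)oxy]octa-1,6-diene | I/C=C\[C@@](C)(O[Si](CC)(CC)CC)CCC=C(C)C | intermediate
8 | methyl (4S,5Z)-6-iodo-4-methyl-4-[(triethylsilyl)oxy]hex-5-enoate | I/C=C\[C@@](C)(O[Si](CC)(CC)CC)CCC(=O)OC | intermediate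
9 | 3-methylbut-3-en-1-ol (isoprenol) | C=C(C)CCO | starting material
10 | isoprenol O,C-dianion (dilithium) | [Li+].[Li+].[CH2-]C(=C)CC[O-] | intermediate
11 | 3-[(phenylselanyl)methyl]but-3-en-1-ol | C=C(C[Se]c1ccccc1)CCO | intermediate
12 | B-alkyl-9-BBN borane from 11 (O-borinate; C11 racemic) | c1ccccc1[Se]CC(CB1C2CCCC1CCC2)CCOB1C2CCCC1CCC2 | intermediate
13 | methyl (4S,5Z)-10-hydroxy-4-methyl-8-[(phenylselanyl)methyl]-4-[(triethylsilyl)oxy]dec-5-enoate (C8 epimers) | COC(=O)CC[C@](C)(O[Si](CC)(CC)CC)/C=C\CC(CCO)C[Se]c1ccccc1 | intermediate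
14 | methyl (4S,5Z)-4-methyl-10-oxo-8-[(phenylselanyl)methyl]-4-[(triethylsilyl)oxy]dec-5-enoate | COC(=O)CC[C@](C)(O[Si](CC)(CC)CC)/C=C\CC(CC=O)C[Se]c1ccccc1 | intermediate
15 | methyl (4S,5Z)-10-[(tert-butyldimethylsilyl)oxy]-4-methyl-8-[(phenylselanyl)methyl]-4-[(triethylsilyl)oxy]deca-5,9-dienoate (9E/9Z) | COC(=O)CC[C@](C)(O[Si](CC)(CC)CC)/C=C\CC(C=CO[Si](C)(C)C(C)(C)C)C[Se]c1ccccc1 | intermediate
16 | (4S,5Z)-10-[(tert-butyldimethylsilyl)oxy]-4-methyl-8-[(phenylselanyl)methyl]-4-[(triethylsilyl)oxy]deca-5,9-dienal | O=CCC[C@](C)(O[Si](CC)(CC)CC)/C=C\CC(C=CO[Si](C)(C)C(C)(C)C)C[Se]c1ccccc1 | intermediate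
17 | hydroxyacetone | CC(=O)CO | starting material
18 | 2-chloro-2-methylpropanal | CC(C)(Cl)C=O | starting material
19 | (3S,4R)-5-chloro-3,4-dihydroxy-5-methylhexan-2-one | CC(=O)[C@@H](O)[C@@H](O)C(C)(C)Cl | intermediate
20 | (1S)-1-[(2R)-3,3-dimethyloxiran-2-yl]-1-hydroxypropan-2-one | CC(=O)[C@@H](O)[C@H]1OC1(C)C | intermediate
21 | (1S)-1-[(2R)-3,3-dimethyloxiran-2-yl]-1-{[(triisopropylsilyl)oxy]methoxy}propan-2-one | CC(=O)[C@@H](OCO[Si](C(C)C)(C(C)C)C(C)C)[C@H]1OC1(C)C | intermediate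
22 | lithium enolate of 21 | [Li+].C=C([O-])[C@@H](OCO[Si](C(C)C)(C(C)C)C(C)C)[C@H]1OC1(C)C | intermediate
23 | (4S)-4-[(2R)-3,3-dimethyloxiran-2-yl]-3-oxo-4-{[(triisopropylsilyl)oxy]methoxy}butanal (enol form) | O=CCC(=O)[C@@H](OCO[Si](C(C)C)(C(C)C)C(C)C)[C@H]1OC1(C)C | intermediate
24 | Knoevenagel 2-acyl enal (1-oxadiene) from 16 and 23 | O=CC(=CCC[C@](C)(O[Si](CC)(CC)CC)/C=C\CC(C=CO[Si](C)(C)C(C)(C)C)C[Se]c1ccccc1)C(=O)[C@@H](OCO[Si](C(C)C)(C(C)C)C(C)C)[C@H]1OC1(C)C | intermediate
25 | (4aS,7S,11aR,13S,14R) hetero-Diels–Alder adduct: 1-OTBS, 7-OTES, 8Z-ene, 11-CH2SePh, 12-oxo, 13-OTOM, 14,15-epoxide | c1ccccc1[Se]CC1C/C=C\[C@@](C)(O[Si](CC)(CC)CC)CC[C@@H]2C(C(=O)[C@@H](OCO[Si](C(C)C)(C(C)C)C(C)C)[C@H]3OC3(C)C)=COC(O[Si](C)(C)C(C)(C)C)[C@@H]12 | intermediate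
26 | selenoxide of 25 | O=[Se](c1ccccc1)CC1C/C=C\[C@@](C)(O[Si](CC)(CC)CC)CC[C@@H]2C(C(=O)[C@@H](OCO[Si](C(C)C)(C(C)C)C(C)C)[C@H]3OC3(C)C)=COC(O[Si](C)(C)C(C)(C)C)[C@@H]12 | intermediate
27 | (4aS,7S,11aR,13S,14R) 11-methylene 12-ketone: 1-OTBS, 7-OTES, 8Z-ene, 13-OTOM, 14,15-epoxide | C=C1C/C=C\[C@@](C)(O[Si](CC)(CC)CC)CC[C@@H]2C(C(=O)[C@@H](OCO[Si](C(C)C)(C(C)C)C(C)C)[C@H]3OC3(C)C)=COC(O[Si](C)(C)C(C)(C)C)[C@@H]12 | intermediate
28 | (4aS,7S,11aR,12R,13R,14R) 12-alcohol of 27 | C=C1C/C=C\[C@@](C)(O[Si](CC)(CC)CC)CC[C@@H]2C([C@@H](O)[C@@H](OCO[Si](C(C)C)(C(C)C)C(C)C)[C@H]3OC3(C)C)=COC(O[Si](C)(C)C(C)(C)C)[C@@H]12 | intermediate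
29 | lactol tetraol (1-OH anomers; 7-, 12-, 13-OH) | C=C1C/C=C\[C@@](C)(O)CC[C@@H]2C([C@@H](O)[C@@H](O)[C@H]3OC3(C)C)=COC(O)[C@@H]12 | intermediate
30 | (1R,4aS,7S,11aR,12R,13R,14R) 1,12,13-triacetate, 7-OH, 8Z-ene | C=C1C/C=C\[C@@](C)(O)CC[C@@H]2C([C@@H](OC(C)=O)[C@@H](OC(C)=O)[C@H]3OC3(C)C)=CO[C@H](OC(C)=O)[C@@H]12 | intermediate
31 | CNP0134792.1 (1R,4aS,7S,8R,9R,11aR,12R,13R,14R) | C=C1C[C@H]2O[C@H]2[C@@](C)(O)CC[C@@H]2C([C@@H](OC(C)=O)[C@@H](OC(C)=O)[C@H]3OC3(C)C)=CO[C@H](OC(C)=O)[C@@H]12 | target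

**Step count and risks**
Total: 19 steps. Longest linear sequence: 15 steps (1–6, 8–11, 15–19, from geraniol).

Most likely to fail, first: step 15. The nine-membered ring may not close, the ketone oxygen rather than the formyl oxygen may act as the heterodiene terminus, or the remote C7 centre may not control the face. The fallback forms the two rings one after the other, setting out from 8, 11 (through borane 12) and 23 and coming back at 27. Hydrodeiodination of 8 (Bu3SnH, cat. Pd(PPh3)4) gives methyl (S)-4-methyl-4-[(triethylsilyl)oxy]hex-5-enoate F1, and DIBAL-H at −78 °C gives (S)-4-methyl-4-[(triethylsilyl)oxy]hex-5-enal F2. Borane 12 is coupled with vinyl bromide under the step 8 palladium conditions to 3-[(phenylselanyl)methyl]hex-5-en-1-ol F3, which is oxidised (SO3·pyridine, DMSO) to 3-[(phenylselanyl)methyl]hex-5-enal F4 and silylated (TBSOTf, Et3N) to its TBS enol ether F5. An intermolecular three-component Knoevenagel/hetero-Diels–Alder reaction of F2, 23 and F5 (EDDA, MeCN, 0.5 M) gives, after separation of the 4a,11a-trans isomer, the monocyclic dihydropyran diene F6. Selenoxide elimination (mCPBA, then i-Pr2NH) gives the triene F7, and ring-closing metathesis of the C7 vinyl and C10 allyl groups (Grubbs II, toluene, 80 °C, 1 mM) closes the (Z)-cyclononene to 27.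

Second: step 17. The vinylogous-ester ketone may be sluggish, or the epoxide oxygen may compete for zinc and erode the anti selectivity. The fallback inverts instead of reducing directly, setting out from 27 and coming back at 30. L-Selectride (THF, −78 °C, Felkin–Anh, no chelation) gives the (12S)-alcohol F8. Mitsunobu reaction with acetic acid (PPh3, DIAD, toluene, 0 °C) inverts C12 to the (12R)-acetate F9. Fluoride deprotection and acetylation as in step 18 (now acylating only C1-OH and C13-OH) then give 30.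

Third: step 18. The free lactol is sensitive, and acylation may favour the axial 1-epimer. The fallback sets the anomeric centre by SN2 displacement, setting out from 29 and coming back at 30. If acetylation of 29 gives mainly the 1-epi triacetate F10, hydrazinium acetate (DMF, 0 °C) cleaves only the anomeric ester to give the lactol 12,13-diacetate F11. Cl3CCN/DBU converts this into the thermodynamic axial trichloroacetimidate F12, and acetic acid (CH2Cl2, 23 °C) displaces the imidate with inversion, as in uncatalysed glycosyl ester formation, to give 30.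

**Further compounds**
F1 | step 15 | methyl (S)-4-methyl-4-[(triethylsilyl)oxy]hex-5-enoate | C=C[C@@](C)(O[Si](CC)(CC)CC)CCC(=O)OC
F2 | step 15 | (S)-4-methyl-4-[(triethylsilyl)oxy]hex-5-enal | C=C[C@@](C)(O[Si](CC)(CC)CC)CCC=O
F3 | step 15 | 3-[(phenylselanyl)methyl]hex-5-en-1-ol | C=CCC(C[Se]c1ccccc1)CCO
F4 | step 15 | 3-[(phenylselanyl)methyl]hex-5-enal | C=CCC(C[Se]c1ccccc1)CC=O
F5 | step 15 | TBS enol ether of F4 | C=CCC(C[Se]c1ccccc1)C=CO[Si](C)(C)C(C)(C)C
F6 | step 15 | monocyclic dihydropyran diene (4aS,11aR; 7-vinyl, 11-CH2SePh, 11-allyl) | c1ccccc1[Se]CC(CC=C)[C@@H]1C(O[Si](C)(C)C(C)(C)C)OC=C(C(=O)[C@@H](OCO[Si](C(C)C)(C(C)C)C(C)C)[C@H]2OC2(C)C)[C@H]1CC[C@](C)(O[Si](CC)(CC)CC)C=C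
F7 | step 15 | triene from F6 (11-methylene) | C=CCC(=C)[C@@H]1C(O[Si](C)(C)C(C)(C)C)OC=C(C(=O)[C@@H](OCO[Si](C(C)C)(C(C)C)C(C)C)[C@H]2OC2(C)C)[C@H]1CC[C@](C)(O[Si](CC)(CC)CC)C=C
F8 | step 17 | (12S)-alcohol (12-epimer of 28) | C=C1C/C=C\[C@@](C)(O[Si](CC)(CC)CC)CC[C@@H]2C([C@H](O)[C@@H](OCO[Si](C(C)C)(C(C)C)C(C)C)[C@H]3OC3(C)C)=COC(O[Si](C)(C)C(C)(C)C)[C@@H]12
F9 | step 17 | (12R)-acetate of 28 | C=C1C/C=C\[C@@](C)(O[Si](CC)(CC)CC)CC[C@@H]2C([C@@H](OC(C)=O)[C@@H](OCO[Si](C(C)C)(C(C)C)C(C)C)[C@H]3OC3(C)C)=COC(O[Si](C)(C)C(C)(C)C)[C@@H]12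
F10 | step 18 | 1-epi triacetate (1S epimer of 30) | C=C1C/C=C\[C@@](C)(O)CC[C@@H]2C([C@@H](OC(C)=O)[C@@H](OC(C)=O)[C@H]3OC3(C)C)=CO[C@@H](OC(C)=O)[C@@H]12
F11 | step 18 | lactol 12,13-diacetate | C=C1C/C=C\[C@@](C)(O)CC[C@@H]2C([C@@H](OC(C)=O)[C@@H](OC(C)=O)[C@H]3OC3(C)C)=COC(O)[C@@H]12
F12 | step 18 | axial 1-O-trichloroacetimidate | C=C1C/C=C\[C@@](C)(O)CC[C@@H]2C([C@@H](OC(C)=O)[C@@H](OC(C)=O)[C@H]3OC3(C)C)=CO[C@@H](OC(=N)C(Cl)(Cl)Cl)[C@@H]12
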